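Teal is read at 50 min, but set the clock aside at first and ask how far the first exchange has gone by then. The complex takes up incoming ligand twice, giving off leaving ligand each time. The capture agent can hold at most 2.00% of the charge, so keep it out of the balance for now, and set aside the crystals and the back step too.

| setting | elm | ash | teal | amber |
|---|---|---|---|---|
| starting complex | 0.50 M | 0.50 M | 0.50 M | 0.50 M |
| incoming ligand | 0.26 equiv | 2.6 equiv | 3.00 equiv | 0.500 equiv |
| capture agent | 10 mM | 10 mM | 10.0 mM | 10.0 mM |
| remark | run made earlier | run made earlier |  |  |
| time |  |  | 50 min | 50 min |

| run | time / min | complex with two exchanged / % | starting complex / % |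
|---|---|---|---|
| elm | 3.00 | 0 | 96.5 |
| elm | 4.00 | 0 | 95.6 |
| elm | 6.00 | 0 | 94.1 |
| elm | 10.0 | 0.3 | 91.1 |
| elm | 15.0 | 0 | 90.3 |
| elm | 25.0 | 0 | 83.6 |
| elm | 40.0 | 0 | 79.6 |
| ash | 5.00 | 1.8 | 56.6 |
| ash | 10.0 | 2.9 | 36.9 |
| ash | 15.0 | 5.8 | 24.6 |
| ash | 20.0 | 8.7 | 15.9 |
| ash | 25.0 | 10.4 | 10.0 |
| ash | 30.0 | 13.3 | 7.4 |
| ash | 40.0 | 16.9 | 2.9 |

(each reading ± 1 percentage point)

- for leaving ligand the crystals are counted in
- as a solid, counted per litre of solution: crystals
- what may be going on: starting complex + incoming ligand -> leaving ligand + complex with one exchanged; complex with one exchanged + incoming ligand <-> leaving ligand + complex with two exchanged; complex with one exchanged + capture agent -> trapped intermediate; crystals <-> leaving ligand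

* which of these holds the largest part of the starting complex at the end of teal (complex with one exchanged / starting complex / complex with two exchanged)
* which of these holds the largest part of the starting complex at the end of amber (complex with one exchanged / starting complex / complex with two exchanged)
* amount of complex with two exchanged at the end of teal, in percent of the starting complex charged

Begin with the first rate constant. In ash at 25.0 min, [starting complex] reads 10.0% of its charge and the balance puts [incoming ligand] at 0.798 M. For a bimolecular step, the ratio of ligand to complex, taken against its value at the start, grows as the exponential of constant times excess times time, which reads 0.0907 M⁻¹ min⁻¹.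

Next take the second constant from the late rise in ash. In ash, complex with two exchanged gains 0.00410 min⁻¹ as a fraction of the charge. Divide this by the share of complex with one exchanged, taken from the balance, and by [incoming ligand] at 30.0 min, 0.771 M, which reads 0.00671 M⁻¹ min⁻¹.

Both steps use the same ligand, so their ratio loses [incoming ligand]. That ratio, the selectivity factor s, second constant over first, reads 0.0740. Two equal sites would give 0.5, the zero of this scale, and ash reads lower.

Now let m be the fraction of starting complex left. Integrating gives complex with one exchanged as (m^s − m)/(1 − s) of the charge, and complex with two exchanged as the remainder, with the capture agent still kept out. In teal the ligand excess is 1.00 M, so my reckoning gives m = 0.714%. That makes 74.2% with one exchanged, more than the 25.1% with two. In amber the ligand is the limiting reagent, and the bimolecular law solved for that charge leaves m = 59.6%, more than the rest of the charge, so starting complex leads there.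

The forecast, which puts the second step “about ten times slower”, names complex with one exchanged for teal and starting complex for amber, and gives 26%, above my figure.

The flask gives complex with one exchanged for teal, starting complex for amber, and 26.4% with two exchanged in teal.

    starting complex + incoming ligand → leaving ligand + complex with one exchanged (k = 0.0920 M⁻¹ min⁻¹)
    complex with one exchanged + incoming ligand ⇌ leaving ligand + complex with two exchanged (K = 5.10, k = 0.00790 M⁻¹ min⁻¹)
    complex with one exchanged + capture agent → trapped intermediate (k = 0.160 M⁻¹ min⁻¹)
    crystals ⇌ leaving ligand, rate k4*(cs4 - [leaving ligand]) while solid is left; crystals form when [leaving ligand] > cs4 (solubility = 0.330 M, k = 10.0 min⁻¹)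

Read teal earlier, at 12 min, where the simulated starting complex is 25.1%. Put that m and the s from ash into the rule. It gives 70.4% with one exchanged and 4.50% with two. Teal at that time holds 69.0% with one exchanged and 5.16% with two.

Readings and results were computed for substances that don't exist; noise was put on by code.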